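In the blue run 14.3% of the electrophile is left at 10.0 d, though the nucleophile was charged at 1.80 equivalents. I have to account for that leftover before I judge these flasks, which differ in free base.

the same everywhere: electrophile 0.016 M; nucleophile 0.0288 M
- blue: free base 0.014 M; run made earlier
- eta: free base 0.0180 M; time 10 d
- theta: free base 0.0300 M; time 10 d
- gamma: free base 0.0230 M; time 10 d

blue run (percent of the electrophile charged)

| time / d | electrophile / % | product / % |
|---|---|---|
| 0.833 | 55.9 | 43.4 |
| 2.50 | 31.2 | 69.1 |
| 5.00 | 20.4 | 79.6 |
| 8.00 | 16.5 | 84.2 |
| 10.0 | 14.3 | 85.9 |

(each reading ± 0.5 percentage points)

- the analysis behind the earlier runs scatters by 0.5 percentage points, standard deviation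
- a reading or a percentage of product counts all its forms, free or not
- no earlier run changes the charge of free base; that part of a forecast is a guess

* part of the electrophile that has reacted at the end, eta
* part of the electrophile that has reacted at the end, theta
* part of the electrophile that has reacted at the end, gamma
* what raising the concentration of free base from its lowest to its highest value here does to the part of the electrophile that has reacted (changes below 5 percentage points count as none) (no change / it falls / it rises)

If each turnover sets an acid free, two extreme flasks can be solved in the head. In the first, free base takes the acid, one nucleophile goes per turnover, and the electrophile can react to the end. In the second, free base stands idle and the nucleophile takes the acid as well, so the nucleophile becomes the limiting reagent and the reaction stops at the two-for-one mark, 90.0%, the fraction of the electrophile that the nucleophile can pay for at two per turnover.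

Each version turns a reading into a rate number that should stay constant. The first gives 0.451 d⁻¹ at 0.833 d and 0.162 d⁻¹ at 10.0 d, falling to a third. The second gives 0.551 d⁻¹ and 0.548 d⁻¹, level. So blue sits at the second end, despite its 0.875 equivalents of free base. No run changes free base, so this is a guess, but I expect the new flasks to repeat blue: 85.7% reacted at 10 d, below the mark, with no change between them.

The forecast reads the stall differently, “each turnover consumes one base”, and gives 97% for eta, 99.8% for gamma and 99.9% for theta, with the trend no change. We differ on the numbers and agree on the trend.

The flasks give 85.9% for eta, 86.0% for gamma and 86.0% for theta, a shift of 0.091 percentage points, so the trend is no change.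

    electrophile + nucleophile ⇌ acid set free + product (K = 0.144, k = 0.0243 M⁻¹ min⁻¹)
    crystals ⇌ product, rate k2*(cs2 - [product]) while solid is left; crystals form when [product] > cs2 (solubility = 0.570 mM, k = 0.0452 min⁻¹)
    acid set free + free base ⇌ salt of the base (K = 118 M⁻¹, k = 0.223 M⁻¹ min⁻¹)
    nucleophile + acid set free ⇌ protonated nucleophile, settled at all times (K = 1.70 × 10⁵ M⁻¹)

In eta, electrophile and nucleophile go on reacting while free nucleophile falls from 11.9% of its charge at 5.00 d to 5.08% at 10.0 d, when 47.2% of that charge is protonated nucleophile and 99.4% of the free base is still free. Eta then creeps to 90.3% at 100 d, about the mark of 90.0%, and theta to 90.9%, just past it.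

Take a neighbour of gamma with the nucleophile cut to 0.450 equiv: the mark gives 22.5%. Computed, that neighbour reaches 24.1% at 10.0 d, with 75.9% of its electrophile left.

The earlier runs and the new flask were generated by integration from invented constants; scatter was added.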